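The ansa chain is numbered C1 (amide carbonyl) to C17 (aryl ketone); C14 carries the lactone carbonyl and C11 the lactone oxygen. The methyl/oxygen array C6–C12 is mirror-symmetric about C9. That hidden symmetry is unlocked by a [4+3] cycloaddition of furan with the oxyallyl cation of 2,4-dibromopentan-3-one. In one operation it closes a seven-membered ring, forms C10–C11 (the δ-carbon of the tetrahydropyranone ring to its exocyclic methine) and C7–C8, and sets four stereocentres in a meso oxabicyclic template. Desymmetrising methylative ring opening, ozonolysis, aldol lactonisation and crotylation unfold the chain; Nozaki–Hiyama–Kishi coupling and ring-closing metathesis then attach and close the naphthoquinone ansa ring.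

Key step: step 1

Remark: in step 4 the ligand antipode that methylates the alkene carbon next to the future C11 is required; (R)-Tol-BINAP is written, and its mirror image is used should the sense prove opposite.

Aromatic positions are primed: quinone carbonyls C1′ and C4′, amide on C3′, hydroxyls on C5′ and C7′, methyl on C6′, ketone on C8′.

**Steps 1–4: oxabicyclic template to the cycloheptenol**

Step 1
Reactants: 1 2,4-dibromopentan-3-one; 2 furan
Product: 4 meso-(1R,2S,4R,5S)-2,4-dimethyl-8-oxabicyclo[3.2.1]oct-6-en-3-one, via zinc oxyallyl cation 3 (not isolated)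
Conditions: zinc–copper couple (Zn/Cu), furan (5 equiv), DME, −15 °C to rt
Reagents that add atoms: none
Why: Zinc reduces 1 to a bromozinc enolate that ionises to the W-shaped (Z,Z) oxyallyl cation 3, which furan captures in an oxyallyl cation [4+3] cycloaddition (4π diene plus 2π allyl cation), the closest known reaction type being the classical furan/α,α′-dihaloketone cycloaddition. The cycloaddition closes the seven-membered carbocycle, and with it the oxygen-bridged six-membered ketone ring, by forming C10–C11 and C7–C8 suprafacially on both partners. The four new stereocentres (C7, C8, C10, C11) are controlled by the W geometry of 3 (methyls cis) and by the compact transition state (methyls equatorial), giving the meso cis-diequatorial adduct in which each methyl is syn to its neighbouring C–O bond; C8, C10 and C11 persist to the target. The step needs diastereoselectivity over the diaxial and trans adducts, which the zinc-bound cation at low temperature should secure, and fast capture of the cation, which excess furan secures; the twofold symmetry of both partners removes any regiochemical issue. Absolute configuration is not fixed here because 4 is meso; it is set by the desymmetrising opening in step 4.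

Step 2
Reactants: 4 meso bicyclic ketone
Product: 5 meso-2,4-dimethyl-8-oxabicyclo[3.2.1]oct-6-en-3-endo-ol (axial hydroxyl)
Conditions: LiBH(s-Bu)3, THF, −78 °C; aq. NH4Cl
Reagents that add atoms: none
Why: The bulky borohydride should attack the ketone from the equatorial direction, away from the C6=C7 bridge, so the C9 carbinol becomes axial (endo), anti to both flanking methyls as the target requires (substrate-controlled hydride reduction).

Step 3
Reactants: 5 endo alcohol
Product: 6 3-endo-(tert-butyldimethylsilyloxy)-2,4-dimethyl-8-oxabicyclo[3.2.1]oct-6-ene (meso)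
Conditions: TBSOTf, 2,6-lutidine, CH2Cl2, 0 °C
Reagents that add atoms: tert-butyldimethylsilyl triflate, CC(C)(C)[Si](C)(C)OS(=O)(=O)C(F)(F)F
Why: Silyl ether protection of the hindered axial alcohol with the silyl triflate masks C9–OH for the organometallic and oxidative steps ahead.

Step 4
Reactants: 6 meso silyl ether
Product: 7 (1R,2R,5R,6R,7S)-6-(tert-butyldimethylsilyloxy)-2,5,7-trimethylcyclohept-3-en-1-ol (OH and 2-methyl cis; 5-methyl, 6-silyloxy and 7-methyl mutually cis and trans to OH)
Conditions: Me2Zn, Pd(MeCN)2Cl2 (5 mol %), (R)-Tol-BINAP (5 mol %), Zn(OTf)2 (10 mol %), ClCH2CH2Cl, 80 °C; aq. NH4Cl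
Reagents that add atoms: dimethylzinc, C[Zn]C
Why: Palladium-catalysed enantioselective alkylative ring opening (exo carbopalladation, then β-oxygen elimination) should break the C7–O bond of the template, deliver the C12 methyl cis to the C11 hydroxyl, and turn the meso compound into one enantiomer by ligand-controlled choice between the enantiotopic alkene carbons.

**Steps 5–7: the C14–C16 acyl unit**

Step 5
Reactants: 8 3-(tert-butyldimethylsilyloxy)propanal
Product: 9 (Z)-tert-butyl[(4-iodopent-3-en-1-yl)oxy]dimethylsilane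
Conditions: EtPPh3I, n-BuLi, THF; I2, −78 °C; NaN(SiMe3)2; then 8, −78 °C to rt
Reagents that add atoms: ethyltriphenylphosphonium iodide, CC[P+](c1ccccc1)(c1ccccc1)c1ccccc1.[I-]; iodine, II
Why: Stork–Zhao-type Wittig olefination with the α-iodo ylide should give the trisubstituted (Z)-vinyl iodide (chain cis to iodine), which encodes the C15=C16 geometry.

Step 6
Reactants: 9 (Z)-vinyl iodide silyl ether
Product: 11 (Z)-4-iodopent-3-enoic acid, via (Z)-4-iodopent-3-en-1-ol 10 (not isolated)
Conditions: CrO3, H2SO4, acetone/H2O, 0 °C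
Reagents that add atoms: water, O
Why: Jones oxidation cleaves the primary silyl ether in the acidic medium and oxidises the liberated alcohol to the acid without touching the vinyl iodide.

Step 7
Reactants: 11 (Z)-4-iodopent-3-enoic acid; 12 (S)-4-benzyloxazolidin-2-one
Product: 14 (S)-4-benzyl-3-[(Z)-4-iodopent-3-enoyl]oxazolidin-2-one, via mixed pivalic anhydride 13 (not isolated)
Conditions: t-BuCOCl, Et3N, THF, −20 °C; then 12, LiCl, rt
Reagents that add atoms: none
Why: N-Acylation of the oxazolidinone through the mixed pivalic anhydride under LiCl/Et3N avoids strong base, so the β,γ-alkene should stay in place.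

**Steps 8–11: unfolding the template into the C6–C16 fragment**

Step 8
Reactants: 7 cycloheptenol
Product: 16 2-[4-(tert-butyldimethylsilyloxy)-6-hydroxy-3,5-dimethyltetrahydropyran-2-yl]propanal (C7–C13 unit; hemiacetal at C7, anomer mixture; C8–C12 configured as in 40), via secondary ozonide 15 (not isolated)
Conditions: O3, CH2Cl2, −78 °C; PPh3, −78 °C to rt; used crude
Reagents that add atoms: ozone, [O-][O+]=O
Why: Ozonolysis with reductive work-up cleaves the C7=C13 alkene, the last carbocyclic bond of the template, and the free C11 hydroxyl closes a six-membered hemiacetal onto the C7 aldehyde, which leaves only the C13 aldehyde free and so differentiates the termini.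

Step 9
Reactants: 16 lactol aldehyde; 14 iodopentenoyl oxazolidinone
Product: 19 δ-lactone aldehyde: tetrahydropyran-2-one with 3-[(Z)-2-iodoprop-1-enyl], 4-hydroxy, 5-methyl and 6-[3-(tert-butyldimethylsilyloxy)-4-oxopentan-2-yl] groups (ring substituents all trans; C8–C14 as in 40), via boron dienolate 17 (not isolated), via lactol aldol adduct 18 (not isolated)
Conditions: 14 (2.2 equiv), Bu2BOTf, Et3N, CH2Cl2, −78 to 0 °C; 16, −78 to −10 °C; pH 7 buffer, MeOH, H2O2; then DMAP (0.2 equiv), CH2Cl2, rt
Reagents that add atoms: none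
Why: Evans syn-aldol addition of the (Z)-boron dienolate at its α-carbon should set C13 and C14 under auxiliary control, and DMAP-promoted ring–chain equilibration lets the C11 hydroxyl displace the oxazolidinone to close the δ-lactone (all substituents equatorial, so C14 is also thermodynamically secured) while releasing the C7 aldehyde.

Step 10
Reactants: 19 δ-lactone aldehyde
Product: 20 homoallylic alcohol: lactone of 19 with the side chain extended to (2S*-type) –CH(CH3)–CH(OTBS)–CH(CH3)–CH(OH)–CH(CH3)–CH=CH2 (C6–C14 configured as in 40; C7 and C13 hydroxyls free)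
Conditions: (E)-but-2-ene, KOt-Bu, n-BuLi, THF, −78 to −45 °C; (−)-Ipc2BOMe; BF3·OEt2; then 19, −78 °C; NaBO3·4H2O
Reagents that add atoms: (E)-crotyldiisopinocampheylborane, C/C=C/CB([C@@H]1C[C@@H]2C[C@@H](C2(C)C)[C@H]1C)[C@@H]1C[C@@H]2C[C@@H](C2(C)C)[C@H]1C
Why: Brown (E)-crotylboration through a chair transition state should give the 6,7-anti relationship, and the reagent's si-face preference coincides with Felkin–Anh attack on the α-methyl aldehyde (matched pair), setting C6 and C7 while the lactone is left alone.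

Step 11
Reactants: 20 homoallylic alcohol
Product: 21 tris(tert-butyldimethylsilyl) vinyl iodide fragment (C6–C16; silyl ethers at C7, C9 and C13)
Conditions: TBSOTf, 2,6-lutidine, CH2Cl2, −78 to 0 °C
Reagents that add atoms: tert-butyldimethylsilyl triflate, CC(C)(C)[Si](C)(C)OS(=O)(=O)C(F)(F)F
Why: Silyl ether formation with the triflate and a hindered pyridine base at low temperature should protect both secondary alcohols without base-induced elimination of the β-oxygenated lactone.

**Steps 12–18: naphthalene aldehyde carrying the dienamide**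

Step 12
Reactants: 22 methyl 2-methyl-3-oxobutanoate
Product: 23 1-methoxy-2-methyl-1,3-bis(trimethylsilyloxy)buta-1,3-diene
Conditions: TMSOTf (2.2 equiv), Et3N, Et2O, 0 °C; used crude
Reagents that add atoms: trimethylsilyl triflate, C[Si](C)(C)OS(=O)(=O)C(F)(F)F
Why: Double O-silylation of the β-keto ester (silyl enol ether formation at both enolisable sites) gives the electron-rich 1,3-bis(silyloxy)diene.

Step 13
Reactants: 23 bis(silyloxy)diene; 24 2,6-dibromo-1,4-benzoquinone
Product: 26 2-bromo-6,8-dihydroxy-7-methylnaphthalene-1,4-dione, via primary cycloadduct 25 (not isolated)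
Conditions: CH2Cl2, −40 °C to rt; then 1 M HCl, THF
Reagents that add atoms: none
Why: Regioselective Diels–Alder reaction, in which the nucleophilic CH2 terminus of the diene adds to the unsubstituted quinone carbon and the ketene-acetal carbon to the brominated one, followed by loss of HBr, methanol and the silyl groups, should build the resorcinol ring with the remaining bromine next to the carbonyl that is peri to the new phenol.

Step 14
Reactants: 26 bromodihydroxynaphthoquinone
Product: 28 2-bromo-1,4,6,8-tetramethoxy-7-methylnaphthalene, via naphthalenetetrol 27 (not isolated)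
Conditions: Na2S2O4, EtOAc/H2O, rt; then Me2SO4, K2CO3, acetone, reflux
Reagents that add atoms: dimethyl sulfate, COS(=O)(=O)OC
Why: Dithionite reduction to the hydroquinone and exhaustive Williamson methylation protect the quinone as its dimethyl ether and both phenols as methyl ethers.

Step 15
Reactants: 28 tetramethoxynaphthalene
Product: 29 6-bromo-2,4,5,8-tetramethoxy-3-methylnaphthalene-1-carbaldehyde
Conditions: Cl2CHOMe, TiCl4, CH2Cl2, −78 to 0 °C; H2O
Reagents that add atoms: dichloromethyl methyl ether, COC(Cl)Cl; water, O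
Why: Rieche formylation should occur at the only free position that is ortho and para to methoxy groups (future C8′), the other free position being flanked and deactivated by bromine.

Step 16
Reactants: 30 acrolein; 31 methyl 2-[bis(2,2,2-trifluoroethoxy)phosphoryl]propanoate
Product: 32 methyl (2Z)-2-methylpenta-2,4-dienoate
Conditions: KN(SiMe3)2, 18-crown-6, THF, −78 °C
Reagents that add atoms: none
Why: Still–Gennari olefination gives the (Z)-trisubstituted ester by fast, kinetically controlled elimination from the trifluoroethyl phosphonate adduct.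

Step 17
Reactants: 32 (Z)-dienoate
Product: 33 (2Z)-2-methylpenta-2,4-dienamide
Conditions: AlMe3, NH4Cl, toluene, 0 to 50 °C; aq. HCl
Reagents that add atoms: ammonium chloride, [NH4+].[Cl-]
Why: Aluminium amide aminolysis of the ester gives the primary amide and should leave the diene geometry untouched.

Step 18
Reactants: 29 bromonaphthaldehyde; 33 (Z)-dienamide
Product: 34 (2Z)-N-(5-formyl-1,4,6,8-tetramethoxy-7-methylnaphthalen-2-yl)-2-methylpenta-2,4-dienamide
Conditions: CuI (0.5 equiv), N,N′-dimethylethylenediamine, K2CO3, toluene, 100 °C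
Reagents that add atoms: none
Why: Copper-catalysed Goldberg amidation couples the aryl bromide with the primary dienamide and places nitrogen at the future C3′.

**Steps 19–24: fragment union, macrocyclisation and unveiling**

Step 19
Reactants: 21 vinyl iodide fragment; 34 naphthaldehyde dienamide
Product: 35 seco carbinol (C17 secondary alcohol joining C16 to C8′; epimer mixture at C17)
Conditions: CrCl2 (6 equiv), NiCl2 (1 mol %), DMSO/THF, rt
Reagents that add atoms: none
Why: Nozaki–Hiyama–Kishi coupling generates a configurationally stable trisubstituted alkenylchromium species that should add chemoselectively to the aryl aldehyde with retention of the (Z)-alkene; the carbinol configuration is irrelevant.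

Step 20
Reactants: 35 seco carbinol
Product: 36 seco aryl enone (C17 ketone)
Conditions: Dess–Martin periodinane, NaHCO3, CH2Cl2, 0 °C to rt
Reagents that add atoms: none
Why: Dess–Martin oxidation of the benzylic, allylic alcohol gives the aryl enone under buffered, non-epimerising conditions.

Step 21
Reactants: 36 seco aryl enone
Product: 37 macrocyclic tetramethoxynaphthalene tris(silyl ether) (ansa ring closed, (2Z,4E)-dienamide)
Conditions: second-generation Grubbs catalyst (15 mol %), toluene, 80 °C, 0.5 mM
Reagents that add atoms: none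
Why: Ring-closing metathesis between the two terminal vinyl groups (the trisubstituted alkenes are inert) should close the ansa ring, 22-membered counted through the lactone oxygen, and form C4=C5 with E geometry as the less strained conjugated diene.

Step 22
Reactants: 37 macrocyclic tetramethoxynaphthalene
Product: 38 macrocyclic 5′,7′-dimethoxy-1′,4′-naphthoquinone tris(silyl ether)
Conditions: (NH4)2Ce(NO3)6, MeCN/H2O, 0 °C
Reagents that add atoms: water, O
Why: Oxidative demethylation with ceric ammonium nitrate should convert the only ring with para-disposed methoxy groups into the 1,4-quinone.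

Step 23
Reactants: 38 dimethoxyquinone
Product: 39 macrocyclic 5′,7′-dihydroxyquinone tris(silyl ether)
Conditions: BCl3, CH2Cl2, −78 to −20 °C; aq. NaHCO3
Reagents that add atoms: none
Why: Chelation-assisted Lewis acid ether cleavage should remove exactly the two aryl methyl groups whose oxygens sit next to a carbonyl (peri to the C4′ quinone carbonyl, ortho to the C17 ketone), leaving silyl ethers, lactone and polyene intact at low temperature.

Step 24
Reactants: 39 dihydroxyquinone tris(silyl ether)
Product: 40 target compound CNP0507423.1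
Conditions: aq. HF (48 %), MeCN, 0 °C to rt
Reagents that add atoms: none
Why: Acidic fluoride desilylation should release the C7, C9 and C13 hydroxyls without opening the lactone or isomerising the enone.

**Compound list**

1 | 2,4-dibromopentan-3-one | CC(Br)C(=O)C(C)Br | starting material
2 | furan | c1ccoc1 | starting material
3 | bromozinc (Z,Z)-1,3-dimethyl-2-oxyallyl cation, W form | C/C=C(\O[Zn]Br)[CH+]C | intermediate
4 | meso-(1R,2S,4R,5S)-2,4-dimethyl-8-oxabicyclo[3.2.1]oct-6-en-3-one | C[C@@H]1C(=O)[C@H](C)[C@@H]2C=C[C@H]1O2 | intermediate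
5 | meso-2,4-dimethyl-8-oxabicyclo[3.2.1]oct-6-en-3-endo-ol | C[C@@H]1[C@H](O)[C@H](C)[C@@H]2C=C[C@H]1O2 | intermediate
6 | meso-3-endo-(tert-butyldimethylsilyloxy)-2,4-dimethyl-8-oxabicyclo[3.2.1]oct-6-ene | C[C@@H]1[C@H](O[Si](C)(C)C(C)(C)C)[C@H](C)[C@@H]2C=C[C@H]1O2 | intermediate
7 | (1R,2R,5R,6R,7S)-6-(tert-butyldimethylsilyloxy)-2,5,7-trimethylcyclohept-3-en-1-ol | O[C@@H]1[C@H](C)C=C[C@@H](C)[C@@H](O[Si](C)(C)C(C)(C)C)[C@H]1C | intermediate
8 | 3-(tert-butyldimethylsilyloxy)propanal | O=CCCO[Si](C)(C)C(C)(C)C | starting material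
9 | (Z)-tert-butyl[(4-iodopent-3-en-1-yl)oxy]dimethylsilane | C/C(I)=C/CCO[Si](C)(C)C(C)(C)C | intermediate
10 | (Z)-4-iodopent-3-en-1-ol | C/C(I)=C/CCO | intermediate
11 | (Z)-4-iodopent-3-enoic acid | C/C(I)=C/CC(=O)O | intermediate
12 | (S)-4-benzyloxazolidin-2-one | O=C1N[C@@H](Cc2ccccc2)CO1 | starting material
13 | (Z)-4-iodopent-3-enoic pivalic anhydride | C/C(I)=C/CC(=O)OC(=O)C(C)(C)C | intermediate
14 | (S)-4-benzyl-3-[(Z)-4-iodopent-3-enoyl]oxazolidin-2-one | C/C(I)=C/CC(=O)N1[C@@H](Cc2ccccc2)COC1=O | intermediate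
15 | secondary ozonide (1,2,4-trioxolane) of 7 | O[C@@H]1[C@H](C)C2OOC(O2)[C@@H](C)[C@@H](O[Si](C)(C)C(C)(C)C)[C@H]1C | intermediate
16 | 2-[4-(tert-butyldimethylsilyloxy)-6-hydroxy-3,5-dimethyltetrahydropyran-2-yl]propanal (lactol aldehyde, anomer mixture) | O=C[C@@H](C)[C@H]1OC(O)[C@@H](C)[C@@H](O[Si](C)(C)C(C)(C)C)[C@H]1C | intermediate
17 | dibutylboron (Z)-dienolate of 14 | C/C(I)=C/C=C(\OB(CCCC)CCCC)N1[C@@H](Cc2ccccc2)COC1=O | intermediate
18 | syn-aldol adduct of 16 and 14 (lactol intact, C13 hydroxyl, C14 (Z)-2-iodopropenyl, N-acyl oxazolidinone) | O=C1OC[C@H](Cc2ccccc2)N1C(=O)[C@@H](/C=C(/C)I)[C@H](O)[C@@H](C)[C@H]3OC(O)[C@@H](C)[C@@H](O[Si](C)(C)C(C)(C)C)[C@H]3C | intermediate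
19 | δ-lactone aldehyde (C7 aldehyde, C9 silyl ether, C13 hydroxyl, C14 (Z)-2-iodopropenyl) | O=C[C@@H](C)[C@@H](O[Si](C)(C)C(C)(C)C)[C@@H](C)[C@@H]1OC(=O)[C@@H](/C=C(/C)I)[C@H](O)[C@H]1C | intermediate
20 | homoallylic alcohol (C6 methyl and vinyl, C7 and C13 hydroxyls, C9 silyl ether, δ-lactone, vinyl iodide) | C=C[C@H](C)[C@H](O)[C@@H](C)[C@@H](O[Si](C)(C)C(C)(C)C)[C@@H](C)[C@@H]1OC(=O)[C@@H](/C=C(/C)I)[C@H](O)[C@H]1C | intermediate
21 | tris(tert-butyldimethylsilyl) vinyl iodide fragment C6–C16 | C=C[C@H](C)[C@H](O[Si](C)(C)C(C)(C)C)[C@@H](C)[C@@H](O[Si](C)(C)C(C)(C)C)[C@@H](C)[C@@H]1OC(=O)[C@@H](/C=C(/C)I)[C@H](O[Si](C)(C)C(C)(C)C)[C@H]1C | intermediate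
22 | methyl 2-methyl-3-oxobutanoate | COC(=O)C(C)C(C)=O | starting material
23 | 1-methoxy-2-methyl-1,3-bis(trimethylsilyloxy)buta-1,3-diene | COC(O[Si](C)(C)C)=C(C)C(=C)O[Si](C)(C)C | intermediate
24 | 2,6-dibromo-1,4-benzoquinone | O=C1C=C(Br)C(=O)C(Br)=C1 | starting material
25 | primary Diels–Alder adduct of 23 and 24 | O=C1C=C(Br)C(=O)C2(Br)C(OC)(O[Si](C)(C)C)C(C)=C(O[Si](C)(C)C)CC12 | intermediate
26 | 2-bromo-6,8-dihydroxy-7-methylnaphthalene-1,4-dione | O=C1C=C(Br)C(=O)c2c(O)c(C)c(O)cc12 | intermediate
27 | 2-bromo-7-methylnaphthalene-1,4,6,8-tetrol | Oc1cc(Br)c(O)c2c(O)c(C)c(O)cc12 | intermediate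
28 | 2-bromo-1,4,6,8-tetramethoxy-7-methylnaphthalene | COc1cc(Br)c(OC)c2c(OC)c(C)c(OC)cc12 | intermediate
29 | 6-bromo-2,4,5,8-tetramethoxy-3-methylnaphthalene-1-carbaldehyde | COc1cc(Br)c(OC)c2c(OC)c(C)c(OC)c(C=O)c12 | intermediate
30 | acrolein | C=CC=O | starting material
31 | methyl 2-[bis(2,2,2-trifluoroethoxy)phosphoryl]propanoate | COC(=O)C(C)P(=O)(OCC(F)(F)F)OCC(F)(F)F | starting material
32 | methyl (2Z)-2-methylpenta-2,4-dienoate | C=C/C=C(/C)C(=O)OC | intermediate
33 | (2Z)-2-methylpenta-2,4-dienamide | C=C/C=C(/C)C(N)=O | intermediate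
34 | (2Z)-N-(5-formyl-1,4,6,8-tetramethoxy-7-methylnaphthalen-2-yl)-2-methylpenta-2,4-dienamide | C=C/C=C(/C)C(=O)Nc1cc(OC)c2c(C=O)c(OC)c(C)c(OC)c2c1OC | intermediate
35 | seco carbinol (C17 alcohol, epimer mixture) | C=C[C@H](C)[C@H](O[Si](C)(C)C(C)(C)C)[C@@H](C)[C@@H](O[Si](C)(C)C(C)(C)C)[C@@H](C)[C@@H]1OC(=O)[C@@H](/C=C(/C)C(O)c2c(OC)c(C)c(OC)c3c(OC)c(NC(=O)/C(C)=C\C=C)cc(OC)c23)[C@H](O[Si](C)(C)C(C)(C)C)[C@H]1C | intermediate
36 | seco aryl enone | C=C[C@H](C)[C@H](O[Si](C)(C)C(C)(C)C)[C@@H](C)[C@@H](O[Si](C)(C)C(C)(C)C)[C@@H](C)[C@@H]1OC(=O)[C@@H](/C=C(/C)C(=O)c2c(OC)c(C)c(OC)c3c(OC)c(NC(=O)/C(C)=C\C=C)cc(OC)c23)[C@H](O[Si](C)(C)C(C)(C)C)[C@H]1C | intermediate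
37 | macrocyclic tetramethoxynaphthalene tris(silyl ether) | C/C1=C/C=C/[C@H](C)[C@H](O[Si](C)(C)C(C)(C)C)[C@@H](C)[C@@H](O[Si](C)(C)C(C)(C)C)[C@@H](C)[C@@H]2OC(=O)[C@@H](/C=C(/C)C(=O)c3c(OC)c(C)c(OC)c4c(OC)c(NC1=O)cc(OC)c34)[C@H](O[Si](C)(C)C(C)(C)C)[C@H]2C | intermediate
38 | macrocyclic 5′,7′-dimethoxynaphthoquinone tris(silyl ether) | C/C1=C/C=C/[C@H](C)[C@H](O[Si](C)(C)C(C)(C)C)[C@@H](C)[C@@H](O[Si](C)(C)C(C)(C)C)[C@@H](C)[C@@H]2OC(=O)[C@@H](/C=C(/C)C(=O)c3c(OC)c(C)c(OC)c4c3C(=O)C=C(NC1=O)C4=O)[C@H](O[Si](C)(C)C(C)(C)C)[C@H]2C | intermediate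
39 | macrocyclic 5′,7′-dihydroxynaphthoquinone tris(silyl ether) | C/C1=C/C=C/[C@H](C)[C@H](O[Si](C)(C)C(C)(C)C)[C@@H](C)[C@@H](O[Si](C)(C)C(C)(C)C)[C@@H](C)[C@@H]2OC(=O)[C@@H](/C=C(/C)C(=O)c3c(O)c(C)c(O)c4c3C(=O)C=C(NC1=O)C4=O)[C@H](O[Si](C)(C)C(C)(C)C)[C@H]2C | intermediate
40 | CNP0507423.1 | C/C1=C/C=C/[C@H](C)[C@H](O)[C@@H](C)[C@@H](O)[C@@H](C)[C@@H]2OC(=O)[C@@H](/C=C(/C)C(=O)c3c(O)c(C)c(O)c4c3C(=O)C=C(NC1=O)C4=O)[C@H](O)[C@H]2C | target

**Totals**

Total step count: 24. Longest linear sequence: 14 steps (1–4, 8–11, 19–24).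

**Steps most likely to fail**

Step 9. The free hemiacetal hydroxyl of 16, or a bicyclic hemiacetal formed with the C13 aldehyde, may quench the boron dienolate or sequester the aldehyde, and slow ring–chain equilibration may stall the transacylation. The fallback masks the hemiacetal. It sets out from 16, which is silylated (Et3SiCl, imidazole, CH2Cl2) to the anomeric triethylsilyl ether aldehyde F1. The aldol with 14 under the same boron conditions then gives the protected adduct F2. Buffered AcOH/THF/H2O removes the anomeric silyl group to give 18, where ring–chain exchange is acid-catalysed, and DMAP closes the lactone. The fallback comes back to the route at 19.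

Step 21. Oligomerisation, stalling at the stabilised vinylcarbene or poor E/Z control of C4=C5 may defeat macrocyclic metathesis. The fallback moves the ring closure to the C16–C17 bond. It sets out from 21 and 34, which are joined first by intermolecular cross-metathesis (second-generation Grubbs catalyst, excess 34, CH2Cl2, 40 °C) to the open-chain (2Z,4E)-dienamide iodo aldehyde F3, whose alkene isomers can be separated before ring closure. Intramolecular Nozaki–Hiyama–Kishi reaction (CrCl2, NiCl2, DMSO/THF, high dilution) then closes the ansa ring to the macrocyclic carbinol F4. Dess–Martin oxidation returns the route at 37.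

Step 23. Incomplete cleavage of the C7′ methyl ether, or Lewis-acid-induced lactone opening, β-elimination or Z to E drift of the enone, may erode the late-stage demethylation. The fallback inverts the order and uses nucleophilic instead of Lewis-acidic ether cleavage. It sets out from 38, which is first desilylated (aq. HF, MeCN) to the 5′,7′-di-O-methyl ether of the target F5. The two carbonyl-flanked methyl ethers are then removed by magnesium-chelated iodide attack (MgI2·OEt2, THF/toluene, 50 °C). The fallback comes back at 40.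

Further compounds
F1 | step 9 | anomeric triethylsilyl ether of lactol aldehyde 16 | O=C[C@@H](C)[C@H]1OC(O[Si](CC)(CC)CC)[C@@H](C)[C@@H](O[Si](C)(C)C(C)(C)C)[C@H]1C
F2 | step 9 | syn-aldol adduct of F1 and 14 (anomeric triethylsilyl ether of 18) | O=C1OC[C@H](Cc2ccccc2)N1C(=O)[C@@H](/C=C(/C)I)[C@H](O)[C@@H](C)[C@H]3OC(O[Si](CC)(CC)CC)[C@@H](C)[C@@H](O[Si](C)(C)C(C)(C)C)[C@H]3C
F3 | step 21 | open-chain (2Z,4E)-dienamide bearing the C16 vinyl iodide and the C8′ aldehyde (cross-metathesis product of 21 and 34) | C/C(=C/C=C/[C@H](C)[C@H](O[Si](C)(C)C(C)(C)C)[C@@H](C)[C@@H](O[Si](C)(C)C(C)(C)C)[C@@H](C)[C@@H]1OC(=O)[C@@H](/C=C(/C)I)[C@H](O[Si](C)(C)C(C)(C)C)[C@H]1C)C(=O)Nc1cc(OC)c2c(C=O)c(OC)c(C)c(OC)c2c1OC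
F4 | step 21 | macrocyclic C17 carbinol (epimer mixture) | C/C1=C/C=C/[C@H](C)[C@H](O[Si](C)(C)C(C)(C)C)[C@@H](C)[C@@H](O[Si](C)(C)C(C)(C)C)[C@@H](C)[C@@H]2OC(=O)[C@@H](/C=C(/C)C(O)c3c(OC)c(C)c(OC)c4c(OC)c(NC1=O)cc(OC)c34)[C@H](O[Si](C)(C)C(C)(C)C)[C@H]2C
F5 | step 23 | 5′,7′-di-O-methyl ether of the target (free C7, C9, C13 hydroxyls) | C/C1=C/C=C/[C@H](C)[C@H](O)[C@@H](C)[C@@H](O)[C@@H](C)[C@@H]2OC(=O)[C@@H](/C=C(/C)C(=O)c3c(OC)c(C)c(OC)c4c3C(=O)C=C(NC1=O)C4=O)[C@H](O)[C@H]2C
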